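**Plan**

- Retrosynthesis: the O9–angeloyl and O8–tigloyl bonds are cut first, then C11=C12 (back to a C7 acetyl group) and C7–C11, then C4–C5 of ring A (anionic oxy-Cope retron, C2–C7 re-formed), then C7–C8 and C9–C10 (Diels–Alder).
- Enabling feature: ring A (C1, C2, C3, C4, C5, C10) carries the C2 ketone and, side by side, the secondary methyl at C4, the quaternary methyl at C5 and the cis hydrogen at C10, so C4–C5 can be the σ bond made in a [3,3] shift of an alkoxide-bearing 1,5-diene held in a bicyclo[2.2.2]octene.
- Forward order: ring B arises first, as the cyclohexene boat of a bicyclo[2.2.2]octenone (masked o-benzoquinone from 2-methoxy-4-methylphenol plus 1,1-diethoxyethene); (Z)-propenyl addition and the oxy-Cope shift then close ring A; ring B is completed by oxygenation at C9, a two-carbon unit at C7 and the two acylations.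
- Stereochemistry: absolute configuration from resolution of the bicyclic ketone; C4, C5 and C10 from the Z alkene and the boat geometry forced on the [3,3] shift.
- C8 from axial hydride delivery to the enone, C7 from hydroxyl-directed hydrogenation, C9 from oxidation followed by equatorial hydride delivery to the 9-ketone.

Key step: step 4

Remark: decalins are numbered C1–C10 as in eremophilane (ring A = C1–C5 and C10, ring B = C5–C10, methyls on C4 and C5; β = the face of the C5 methyl), and it is assumed that the absolute configuration of the resolved ketone can be assigned by anomalous-dispersion X-ray analysis of the later C7 iodide.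

**Route**

Step 1
Reactants: 1 2-methoxy-4-methylphenol; 2 1,1-diethoxyethene
Product: 4 rac-7,7-diethoxy-3,3-dimethoxy-5-methylbicyclo[2.2.2]oct-5-en-2-one, via masked o-benzoquinone 3 (not isolated)
Conditions: PhI(OAc)2, MeOH, 0 °C, 10 min; then NaHCO3, 2 (10 equiv), 0 °C → rt
Reagents that add atoms: methanol, CO
Why: Oxidative dearomatisation of the guaiacol in methanol gives the electron-poor cyclohexa-2,4-dienone 3, which the very electron-rich ketene acetal should intercept in an inverse-electron-demand Diels–Alder reaction before it dimerises, the nucleophilic CH2 terminus bonding to the δ-carbon of the dienone so that the new ketal carbon sits next to the bridgehead α to the ketone, and only the racemic pair of bridgeheads is created.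

Step 2
Reactants: 4 rac-7,7-diethoxy-3,3-dimethoxy-5-methylbicyclo[2.2.2]oct-5-en-2-one
Product: 5 (1S,4R)-7,7-diethoxy-3,3-dimethoxy-5-methylbicyclo[2.2.2]oct-5-en-2-one
Conditions: preparative SFC, amylose tris(3,5-dimethylphenylcarbamate) phase, CO2/i-PrOH
Reagents that add atoms: none
Why: Resolution by chromatography on a chiral stationary phase should separate the enantiomers of this rigid, non-enolisable ketone, which cannot racemise, and the (1S,4R) fraction is carried on.

Step 3
Reactants: 5 (1S,4R)-7,7-diethoxy-3,3-dimethoxy-5-methylbicyclo[2.2.2]oct-5-en-2-one; 6 (Z)-1-bromoprop-1-ene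
Product: 8 (1S,2S,4R)-7,7-diethoxy-3,3-dimethoxy-5-methyl-2-[(Z)-prop-1-enyl]bicyclo[2.2.2]oct-5-en-2-ol, via (Z)-prop-1-enyllithium 7 (not isolated)
Conditions: 6, Li (1% Na), Et2O, 0 °C; then 5, THF, −78 °C; aq NH4Cl
Reagents that add atoms: none
Why: The alkenyllithium made from the bromide and lithium metal keeps its Z geometry and should undergo 1,2-addition to the non-enolisable ketone from the face of the C5=C6 etheno bridge, the other face being screened by an ethoxy group of the C7 ketal, which sets C2 with the propenyl group syn to the alkene as the [3,3] shift requires.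

Step 4
Reactants: 8 (1S,2S,4R)-7,7-diethoxy-3,3-dimethoxy-5-methyl-2-[(Z)-prop-1-enyl]bicyclo[2.2.2]oct-5-en-2-ol
Product: 11 cis-fused 8,8-diethoxy-1,1-dimethoxy-4β,5β-dimethyl-10βH-decal-6-en-2-one, via potassium alkoxide 9 (not isolated), via potassium enolate 10 (not isolated)
Conditions: KH, 18-crown-6, THF, 0 °C → 65 °C; aq NH4Cl
Reagents that add atoms: none
Why: Deprotonation gives the crown-separated potassium alkoxide 9, whose oxyanion weakens the adjacent C2–C7 bond so that the 1,5-diene C4=C3–C2–C7–C6=C5 undergoes a concerted suprafacial [3,3] sigmatropic shift in which C4–C5 forms as C2–C7 breaks, giving enolate 10 and, on protonation at C3, ketone 11. The closest known reaction type is the anionic oxy-Cope rearrangement of 2-alkenylbicyclo[2.2.2]oct-5-en-2-ols to cis-fused decalinones. Ring A (C1, C2, C3, C4, C5, C10) closes through the single new σ bond C4–C5 inside a six-membered cyclic transition state that the bicycle forces into a boat, while ring B is simply the six-membered ring C5–C10 of the bicycle that survives the cleavage of the third bridge. At C5 the new bond can only form on the alkene face turned toward the propenyl-bearing bridge, so the C5 methyl ends cis to the former bridgehead hydrogen at C10 (cis ring fusion), and because the propenyl group is Z its methyl points into the concave side of the boat array and therefore finishes on the same face of ring A as the C5 methyl. The step needs the [3,3] path to win over retro-aldol-type fragmentation and over loss of alkene geometry, which the ketal (not carbonyl) at C8 and the configurationally stable Z alkene should secure, although heating is planned because the inner methyl group must pass close to the C1 ketal.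

Step 5
Reactants: 11 cis-fused 8,8-diethoxy-1,1-dimethoxy-4β,5β-dimethyl-10βH-decal-6-en-2-one
Product: 13 4β,5β-dimethyl-10βH-decal-6-ene-2,8-dione, via ketal ketone 12 (not isolated)
Conditions: SmI2 (5 equiv), THF/MeOH, −78 °C → rt; then 1 M HCl, THF, rt
Reagents that add atoms: water, O
Why: SmI2 should remove both methoxy groups by reductive cleavage of the α-alkoxy ketone through samarium enolates without touching the isolated alkene or the remote ketal, and the acidic work-up then hydrolyses the allylic diethyl ketal (ketal hydrolysis) to the conjugated enone, no stereocentre being α to either carbonyl.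

Step 6
Reactants: 13 4β,5β-dimethyl-10βH-decal-6-ene-2,8-dione
Product: 14 2,2-ethylenedioxy-4β,5β-dimethyl-10βH-decal-6-en-8-one
Conditions: HOCH2CH2OH, PPTS (cat.), benzene, reflux, Dean–Stark
Reagents that add atoms: ethylene glycol, OCCO
Why: Acid-catalysed ketalisation should be selective for the saturated C2 ketone because the C8 carbonyl would have to give up its conjugation (the selectivity long known for bicyclic enediones), which masks ring A for the enolate, hydride and organometallic steps on ring B.

Step 7
Reactants: 14 2,2-ethylenedioxy-4β,5β-dimethyl-10βH-decal-6-en-8-one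
Product: 16 9β-(tert-butyldimethylsilyloxy)-2,2-ethylenedioxy-4β,5β-dimethyl-10βH-decal-6-en-8-one, via silyl dienol ether 15 (not isolated)
Conditions: LiN(SiMe3)2, THF, −78 °C; TBSOTf; then mCPBA, NaHCO3, CH2Cl2, −20 °C → 0 °C
Reagents that add atoms: tert-butyldimethylsilyl triflate, CC(C)(C)[Si](C)(C)OS(=O)(=O)C(F)(F)F; 3-chloroperbenzoic acid, OOC(=O)c1cccc(Cl)c1
Why: Kinetic deprotonation can only occur at C9 (C5 is quaternary), and Rubottom oxidation of the cross-conjugated silyl dienol ether 15, with the peracid attacking the electron-rich C8=C9 bond from the convex face cis to the C10 hydrogen and a 1,4-silyl shift following, should give the 9β-silyloxy enone, a configuration that is later erased and reset but that places the silyloxy group equatorial and so fixes the shape of ring B.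

Step 8
Reactants: 16 9β-(tert-butyldimethylsilyloxy)-2,2-ethylenedioxy-4β,5β-dimethyl-10βH-decal-6-en-8-one
Product: 17 9β-(tert-butyldimethylsilyloxy)-2,2-ethylenedioxy-7-iodo-4β,5β-dimethyl-10βH-decal-6-en-8-one
Conditions: I2, pyridine, CH2Cl2, 0 °C → rt
Reagents that add atoms: iodine, II
Why: α-Iodination of the enone by the pyridine/iodine addition–elimination sequence is established for cyclohexenones with a quaternary γ-carbon and installs the handle for the C7–C11 bond without touching a stereocentre.

Step 9
Reactants: 17 9β-(tert-butyldimethylsilyloxy)-2,2-ethylenedioxy-7-iodo-4β,5β-dimethyl-10βH-decal-6-en-8-one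
Product: 18 9β-(tert-butyldimethylsilyloxy)-2,2-ethylenedioxy-7-iodo-4β,5β-dimethyl-10βH-decal-6-en-8α-ol
Conditions: NaBH4, CeCl3·7H2O, MeOH, −78 °C → −20 °C
Reagents that add atoms: none
Why: Luche reduction should deliver hydride 1,2 to the iodo enone along the axial trajectory on the convex β face (cis to the axial C10 hydrogen, whereas the α face is covered by the axial C5–C4 bond of ring A), giving the pseudo-equatorial 8α-alcohol trans to the 9β-silyloxy group and leaving the C–I bond intact.

Step 10
Reactants: 18 9β-(tert-butyldimethylsilyloxy)-2,2-ethylenedioxy-7-iodo-4β,5β-dimethyl-10βH-decal-6-en-8α-ol; 19 tributyl(1-ethoxyvinyl)stannane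
Product: 21 7-acetyl-9β-(tert-butyldimethylsilyloxy)-2,2-ethylenedioxy-4β,5β-dimethyl-10βH-decal-6-en-8α-ol, via ethoxyvinyl diene 20 (not isolated)
Conditions: 19, Pd(PPh3)4 (5 mol %), CuI (10 mol %), DMF, 60 °C; then 1 M HCl, THF, 0 °C
Reagents that add atoms: water, O
Why: Stille coupling of the alkenyl iodide with the 1-ethoxyvinylstannane under zerovalent palladium and copper co-catalysis should give the 2-ethoxydiene 20, whose enol ether is hydrolysed by cold dilute acid to the acetyl group while the far less labile dioxolane and silyl ether survive and no stereocentre is affected.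

Step 11
Reactants: 21 7-acetyl-9β-(tert-butyldimethylsilyloxy)-2,2-ethylenedioxy-4β,5β-dimethyl-10βH-decal-6-en-8α-ol
Product: 22 7β-acetyl-9β-(tert-butyldimethylsilyloxy)-2,2-ethylenedioxy-4β,5β-dimethyl-10βH-decalin-8α-ol
Conditions: H2 (1 atm), [Ir(cod)(PCy3)(py)]PF6 (5 mol %), CH2Cl2, rt
Reagents that add atoms: none
Why: In this hydroxyl-directed hydrogenation the cationic iridium complex should bind the allylic 8α-hydroxyl and deliver H2 to the same α face of the C6=C7 bond, which sets C7 with its hydrogen cis to O8 and the acetyl group β, the equatorial and also the more stable arrangement.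

Step 12
Reactants: 22 7β-acetyl-9β-(tert-butyldimethylsilyloxy)-2,2-ethylenedioxy-4β,5β-dimethyl-10βH-decalin-8α-ol
Product: 23 9β-(tert-butyldimethylsilyloxy)-2,2-ethylenedioxy-7β-isopropenyl-4β,5β-dimethyl-10βH-decalin-8α-ol
Conditions: Zn, CH2Br2, TiCl4, THF/CH2Cl2, 0 °C → rt
Reagents that add atoms: dibromomethane, BrCBr
Why: Carbonyl methylenation with the non-basic zinc/dibromomethane/TiCl4 reagent should turn the methyl ketone into the isopropenyl group without enolising the epimerisable C7 or causing retro-aldol cleavage of the β-hydroxy ketone, and it tolerates the free hydroxyl, the ketal and the silyl ether.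

Step 13
Reactants: 23 9β-(tert-butyldimethylsilyloxy)-2,2-ethylenedioxy-7β-isopropenyl-4β,5β-dimethyl-10βH-decalin-8α-ol; 24 (E)-2-methylbut-2-enoyl chloride (tigloyl chloride)
Product: 25 9β-(tert-butyldimethylsilyloxy)-2,2-ethylenedioxy-7β-isopropenyl-4β,5β-dimethyl-10βH-decalin-8α-yl (E)-2-methylbut-2-enoate
Conditions: 24, DMAP, Et3N, CH2Cl2, 0 °C → rt
Reagents that add atoms: none
Why: DMAP-catalysed acylation of the equatorial 8α-hydroxyl through the acylpyridinium ion should install the tiglate, which is the thermodynamically preferred E isomer so that no geometric scrambling is to be feared.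

Step 14
Reactants: 25 9β-(tert-butyldimethylsilyloxy)-2,2-ethylenedioxy-7β-isopropenyl-4β,5β-dimethyl-10βH-decalin-8α-yl (E)-2-methylbut-2-enoate
Product: 26 2,2-ethylenedioxy-9β-hydroxy-7β-isopropenyl-4β,5β-dimethyl-10βH-decalin-8α-yl (E)-2-methylbut-2-enoate
Conditions: HF·pyridine, pyridine, THF, 0 °C → rt
Reagents that add atoms: none
Why: Fluoride-driven desilylation under buffered, slightly acidic conditions should free the 9β-hydroxyl without base-induced migration of the tiglate and without opening the dioxolane.

Step 15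
Reactants: 26 2,2-ethylenedioxy-9β-hydroxy-7β-isopropenyl-4β,5β-dimethyl-10βH-decalin-8α-yl (E)-2-methylbut-2-enoate
Product: 27 2,2-ethylenedioxy-7β-isopropenyl-4β,5β-dimethyl-9-oxo-10βH-decalin-8α-yl (E)-2-methylbut-2-enoate
Conditions: triacetoxyperiodinane (1,1,1-triacetoxy-1,2-benziodoxol-3-one), NaHCO3, CH2Cl2, rt
Reagents that add atoms: none
Why: Dess–Martin oxidation converts the secondary alcohol into the ketone under near-neutral conditions, which should avoid enolisation of the α-acyloxy ketone toward C8 or C10 and thereby erases the provisional C9 configuration only.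

Step 16
Reactants: 27 2,2-ethylenedioxy-7β-isopropenyl-4β,5β-dimethyl-9-oxo-10βH-decalin-8α-yl (E)-2-methylbut-2-enoate
Product: 28 2,2-ethylenedioxy-9α-hydroxy-7β-isopropenyl-4β,5β-dimethyl-10βH-decalin-8α-yl (E)-2-methylbut-2-enoate
Conditions: LiBH(s-Bu)3, THF, −78 °C; AcOH quench at −78 °C
Reagents that add atoms: none
Why: In this ketone reduction under steric approach control the bulky trialkylborohydride should attack C9 along the equatorial trajectory on the β face, because ring B is locked with the C7 and C8 substituents equatorial and the axial approach on the α face is blocked by the 1,3-diaxial C5–C4 bond of ring A, so the axial 9α-alcohol cis to the tiglate results.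

Step 17
Reactants: 28 2,2-ethylenedioxy-9α-hydroxy-7β-isopropenyl-4β,5β-dimethyl-10βH-decalin-8α-yl (E)-2-methylbut-2-enoate; 29 (Z)-2-methylbut-2-enoic acid (angelic acid)
Product: 31 2,2-ethylenedioxy-7β-isopropenyl-4β,5β-dimethyl-8α-[(E)-2-methylbut-2-enoyloxy]-10βH-decalin-9α-yl (Z)-2-methylbut-2-enoate, via mixed anhydride 30 (not isolated)
Conditions: 29, 2,4,6-Cl3C6H2COCl, Et3N, toluene, rt; then 28, toluene, 80 °C
Reagents that add atoms: none
Why: Yamaguchi esterification through the mixed anhydride 30, run without DMAP, is the established way to acylate hindered secondary alcohols with angelic acid without Z to E isomerisation, and the tiglate, which already sits on the less hindered equatorial oxygen and migrates sluggishly, should stay in place.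

Step 18
Reactants: 31 2,2-ethylenedioxy-7β-isopropenyl-4β,5β-dimethyl-8α-[(E)-2-methylbut-2-enoyloxy]-10βH-decalin-9α-yl (Z)-2-methylbut-2-enoate
Product: 32 7β-isopropenyl-4β,5β-dimethyl-2-oxo-8α-[(E)-2-methylbut-2-enoyloxy]-10βH-decalin-9α-yl (Z)-2-methylbut-2-enoate (CNP0249036.3)
Conditions: 1 M HCl, THF, rt
Reagents that add atoms: water, O
Why: Ketal hydrolysis with dilute acid should release the C2 ketone while the two hindered enoates, the isopropenyl group and all six stereocentres, none of which is α to the new carbonyl, remain unchanged.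

**Compound list**

1 | 2-methoxy-4-methylphenol | COc1cc(C)ccc1O | starting material
2 | 1,1-diethoxyethene | C=C(OCC)OCC | starting material
3 | 6,6-dimethoxy-4-methylcyclohexa-2,4-dien-1-one (masked o-benzoquinone, formed in the flask) | COC1(OC)C=C(C)C=CC1=O | intermediate
4 | rac-7,7-diethoxy-3,3-dimethoxy-5-methylbicyclo[2.2.2]oct-5-en-2-one (racemate) | O=C1C(OC)(OC)C2C(C)=CC1C(OCC)(OCC)C2 | intermediate
5 | (1S,4R)-7,7-diethoxy-3,3-dimethoxy-5-methylbicyclo[2.2.2]oct-5-en-2-one | O=C1C(OC)(OC)[C@H]2C(C)=C[C@@H]1C(OCC)(OCC)C2 | intermediate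
6 | (Z)-1-bromoprop-1-ene | C/C=C\Br | starting material
7 | (Z)-prop-1-enyllithium (formed in the flask) | C/C=C\[Li] | intermediate
8 | (1S,2S,4R)-7,7-diethoxy-3,3-dimethoxy-5-methyl-2-[(Z)-prop-1-enyl]bicyclo[2.2.2]oct-5-en-2-ol | C/C=C\[C@@]1(O)C(OC)(OC)[C@H]2C(C)=C[C@@H]1C(OCC)(OCC)C2 | intermediate
9 | potassium alkoxide of 8 (formed in the flask) | C/C=C\[C@@]1([O-])C(OC)(OC)[C@H]2C(C)=C[C@@H]1C(OCC)(OCC)C2.[K+] | intermediate
10 | potassium C2–C3 enolate of 11 (formed in the flask) | C1=C[C@@]2(C)[C@H](C(OC)(OC)C([O-])=C[C@@H]2C)CC1(OCC)OCC.[K+] | intermediate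
11 | cis-fused 8,8-diethoxy-1,1-dimethoxy-4β,5β-dimethyl-10βH-decal-6-en-2-one | C1=C[C@@]2(C)[C@H](C(OC)(OC)C(=O)C[C@@H]2C)CC1(OCC)OCC | intermediate
12 | 8,8-diethoxy-4β,5β-dimethyl-10βH-decal-6-en-2-one (formed in the flask) | C1=C[C@@]2(C)[C@H](CC(=O)C[C@@H]2C)CC1(OCC)OCC | intermediate
13 | 4β,5β-dimethyl-10βH-decal-6-ene-2,8-dione | C1=C[C@@]2(C)[C@H](CC(=O)C[C@@H]2C)CC1=O | intermediate
14 | 2,2-ethylenedioxy-4β,5β-dimethyl-10βH-decal-6-en-8-one | C1=C[C@@]2(C)[C@H](CC3(OCCO3)C[C@@H]2C)CC1=O | intermediate
15 | 8-(tert-butyldimethylsilyloxy)-2,2-ethylenedioxy-4β,5β-dimethyl-10βH-decala-6,8-diene (formed in the flask) | C1=C[C@@]2(C)[C@H](CC3(OCCO3)C[C@@H]2C)C=C1O[Si](C)(C)C(C)(C)C | intermediate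
16 | 9β-(tert-butyldimethylsilyloxy)-2,2-ethylenedioxy-4β,5β-dimethyl-10βH-decal-6-en-8-one | C1=C[C@@]2(C)[C@H](CC3(OCCO3)C[C@@H]2C)[C@@H](O[Si](C)(C)C(C)(C)C)C1=O | intermediate
17 | 9β-(tert-butyldimethylsilyloxy)-2,2-ethylenedioxy-7-iodo-4β,5β-dimethyl-10βH-decal-6-en-8-one | IC1=C[C@@]2(C)[C@H](CC3(OCCO3)C[C@@H]2C)[C@@H](O[Si](C)(C)C(C)(C)C)C1=O | intermediate
18 | 9β-(tert-butyldimethylsilyloxy)-2,2-ethylenedioxy-7-iodo-4β,5β-dimethyl-10βH-decal-6-en-8α-ol | IC1=C[C@@]2(C)[C@H](CC3(OCCO3)C[C@@H]2C)[C@@H](O[Si](C)(C)C(C)(C)C)[C@@H]1O | intermediate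
19 | tributyl(1-ethoxyvinyl)stannane | CCCC[Sn](CCCC)(CCCC)C(=C)OCC | starting material
20 | 9β-(tert-butyldimethylsilyloxy)-7-(1-ethoxyvinyl)-2,2-ethylenedioxy-4β,5β-dimethyl-10βH-decal-6-en-8α-ol (formed in the flask) | C=C(OCC)C1=C[C@@]2(C)[C@H](CC3(OCCO3)C[C@@H]2C)[C@@H](O[Si](C)(C)C(C)(C)C)[C@@H]1O | intermediate
21 | 7-acetyl-9β-(tert-butyldimethylsilyloxy)-2,2-ethylenedioxy-4β,5β-dimethyl-10βH-decal-6-en-8α-ol | CC(=O)C1=C[C@@]2(C)[C@H](CC3(OCCO3)C[C@@H]2C)[C@@H](O[Si](C)(C)C(C)(C)C)[C@@H]1O | intermediate
22 | 7β-acetyl-9β-(tert-butyldimethylsilyloxy)-2,2-ethylenedioxy-4β,5β-dimethyl-10βH-decalin-8α-ol | CC(=O)[C@H]1C[C@@]2(C)[C@H](CC3(OCCO3)C[C@@H]2C)[C@@H](O[Si](C)(C)C(C)(C)C)[C@@H]1O | intermediate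
23 | 9β-(tert-butyldimethylsilyloxy)-2,2-ethylenedioxy-7β-isopropenyl-4β,5β-dimethyl-10βH-decalin-8α-ol | C=C(C)[C@H]1C[C@@]2(C)[C@H](CC3(OCCO3)C[C@@H]2C)[C@@H](O[Si](C)(C)C(C)(C)C)[C@@H]1O | intermediate
24 | (E)-2-methylbut-2-enoyl chloride (tigloyl chloride) | C/C=C(\C)C(Cl)=O | starting material
25 | 9β-(tert-butyldimethylsilyloxy)-2,2-ethylenedioxy-7β-isopropenyl-4β,5β-dimethyl-10βH-decalin-8α-yl (E)-2-methylbut-2-enoate | C=C(C)[C@H]1C[C@@]2(C)[C@H](CC3(OCCO3)C[C@@H]2C)[C@@H](O[Si](C)(C)C(C)(C)C)[C@@H]1OC(=O)/C(C)=C/C | intermediate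
26 | 2,2-ethylenedioxy-9β-hydroxy-7β-isopropenyl-4β,5β-dimethyl-10βH-decalin-8α-yl (E)-2-methylbut-2-enoate | C=C(C)[C@H]1C[C@@]2(C)[C@H](CC3(OCCO3)C[C@@H]2C)[C@@H](O)[C@@H]1OC(=O)/C(C)=C/C | intermediate
27 | 2,2-ethylenedioxy-7β-isopropenyl-4β,5β-dimethyl-9-oxo-10βH-decalin-8α-yl (E)-2-methylbut-2-enoate | C=C(C)[C@H]1C[C@@]2(C)[C@H](CC3(OCCO3)C[C@@H]2C)C(=O)[C@@H]1OC(=O)/C(C)=C/C | intermediate
28 | 2,2-ethylenedioxy-9α-hydroxy-7β-isopropenyl-4β,5β-dimethyl-10βH-decalin-8α-yl (E)-2-methylbut-2-enoate | C=C(C)[C@H]1C[C@@]2(C)[C@H](CC3(OCCO3)C[C@@H]2C)[C@H](O)[C@@H]1OC(=O)/C(C)=C/C | intermediate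
29 | (Z)-2-methylbut-2-enoic acid (angelic acid) | C/C=C(/C)C(O)=O | starting material
30 | (Z)-2-methylbut-2-enoic 2,4,6-trichlorobenzoic anhydride (formed in the flask) | C/C=C(/C)C(=O)OC(=O)c1c(Cl)cc(Cl)cc1Cl | intermediate
31 | 2,2-ethylenedioxy-7β-isopropenyl-4β,5β-dimethyl-8α-[(E)-2-methylbut-2-enoyloxy]-10βH-decalin-9α-yl (Z)-2-methylbut-2-enoate | C=C(C)[C@H]1C[C@@]2(C)[C@H](CC3(OCCO3)C[C@@H]2C)[C@H](OC(=O)/C(C)=C\C)[C@@H]1OC(=O)/C(C)=C/C | intermediate
32 | 7β-isopropenyl-4β,5β-dimethyl-2-oxo-8α-[(E)-2-methylbut-2-enoyloxy]-10βH-decalin-9α-yl (Z)-2-methylbut-2-enoate (CNP0249036.3) | C=C(C)[C@H]1C[C@@]2(C)[C@H](CC(=O)C[C@@H]2C)[C@H](OC(=O)/C(C)=C\C)[C@@H]1OC(=O)/C(C)=C/C | target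

**Step count**

Total step count: 18. Longest linear sequence: 18 steps (from 1 to 32).

**Steps most likely to fail**

Step 1. The ketene acetal may be consumed by protonation and solvolysis in the acetic acid and methanol that accompany the oxidation, while 3 dimerises before it is trapped. The fallback sets out from 1: the oxidation is run without dienophile and 3 is allowed to dimerise to the Diels–Alder dimer F1, which is purified free of acid and methanol. Thermolysis of F1 with an excess of 2 in mesitylene at 220 °C (sealed tube) regenerates 3 by retro-Diels–Alder reaction under neutral conditions and traps it as 4, where the route is rejoined.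

Step 11. The cationic iridium centre may fail to engage the hindered, electron-poor trisubstituted C6=C7 bond on the concave α face, so that reduction is slow or takes place without hydroxyl direction, giving poor facial selectivity at C7. The fallback sets out from 21 and gives up kinetic control: 1,4-reduction of the enone with [(Ph3P)CuH]6 in wet toluene gives, after protonation of the copper enolate, a mixture of 22 and the 7α-acetyl epimer F2. Since C7 is then α to the acetyl carbonyl, DBU in toluene at room temperature should equilibrate F2 into 22, in which the acetyl, hydroxyl and silyloxy groups are all equatorial. The route is rejoined at 22.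

Step 17. Acylation of the axial 9α-hydroxyl, flanked by the ring fusion and the tiglate, may be so slow that the angeloyl donor isomerises from Z to E, or that the tiglate migrates to O9 and O8 is acylated instead, which would scramble the two esters. The fallback sets out from 28 and builds the angelate on the oxygen. Acylation with the small and reactive 2-[bis(2,2,2-trifluoroethoxy)phosphoryl]propanoic acid (DCC, DMAP, CH2Cl2, 0 °C) gives the phosphonopropanoate F3 as a mixture of epimers at the phosphorus-bearing carbon. A Z-selective Horner–Wadsworth–Emmons olefination with acetaldehyde (KN(SiMe3)2, 18-crown-6, THF, −78 °C) then forms the (Z)-2-methylbut-2-enoate directly and rejoins the route at 31.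

**Further compounds**

F1 | step 1 | rac-3,3,10,10-tetramethoxy-7,11-dimethyltricyclo[6.2.2.0(2,7)]dodeca-5,11-diene-4,9-dione (endo Diels–Alder dimer of 3, relative configuration shown) | O=C1C(OC)(OC)[C@H]2C(C)=C[C@@H]1[C@]1(C)C=CC(=O)C(OC)(OC)[C@H]21
F2 | step 11 | 7α-acetyl-9β-(tert-butyldimethylsilyloxy)-2,2-ethylenedioxy-4β,5β-dimethyl-10βH-decalin-8α-ol | CC(=O)[C@@H]1C[C@@]2(C)[C@H](CC3(OCCO3)C[C@@H]2C)[C@@H](O[Si](C)(C)C(C)(C)C)[C@@H]1O
F3 | step 17 | 2,2-ethylenedioxy-7β-isopropenyl-4β,5β-dimethyl-8α-[(E)-2-methylbut-2-enoyloxy]-10βH-decalin-9α-yl 2-[bis(2,2,2-trifluoroethoxy)phosphoryl]propanoate | C=C(C)[C@H]1C[C@@]2(C)[C@H](CC3(OCCO3)C[C@@H]2C)[C@H](OC(=O)C(C)P(=O)(OCC(F)(F)F)OCC(F)(F)F)[C@@H]1OC(=O)/C(C)=C/C
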